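The numbers in the tables were computed for substances that don't exist; scatter was added.

- You count target, but a target molecule can be lost after it is made, so follow one. My supposition is that it turns into side product with a hazard κ times the substrate turned over so far.

all flasks: temperature 0 °C
- red: substrate 13 mM; partner 24 mM; free catalyst 10 µM; run made earlier
- blue: substrate 10 mM; partner 24 mM; free catalyst 10 µM; run made earlier
- birch: substrate 20 mM; partner 24.0 mM; free catalyst 40 µM; time 80 min
- larch: substrate 20 mM; partner 24.0 mM; free catalyst 2.5 µM; time 80 min
- alder: substrate 20 mM; partner 24.0 mM; free catalyst 5.0 µM; time 80 min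
- oak: substrate 20 mM; partner 24.0 mM; free catalyst 10 µM; time 80 min
- elm: substrate 20 mM; partner 24.0 mM; free catalyst 30 µM; time 80 min

- red (time / min: target / %, side product / %, substrate / %): 1.33: 2.6, 0, 98.0; 3.00: 3.4, 0.8, 95.5; 6.00: 9.9, 0.9, 91.6; 15.0: 17.4, 0, 82.3
- blue (time / min: target / %, side product / %, substrate / %): 4.00: 6.0, 0.6, 95.6; 8.00: 11.5, 0.3, 85.6; 12.0: 19.6, 0, 81.8; 15.0: 22.2, 2.8, 76.4

(scatter of a reading: 1 percentage point)

- ranking by share of target in all that became target or side product, from high to low, at 80 min (birch / larch / alder / oak / elm)
- the share of target in all that became target or side product of the flask you put first, at 80 min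
- the share of target in all that became target or side product of the flask you put last, at 80 min

- the earlier runs were read with a standard deviation of 1 percentage point
- no earlier run changes the charge of free catalyst; that part of a forecast is a guess

- First link: the turnover frequency, substrate lost per catalyst and minute at the last reading, is 15.3 min⁻¹ in red and 15.7 min⁻¹ in blue, close despite different substrate charges. So I take the rate r as zero order in substrate and, as a guess, proportional to catalyst.
- Second link: averaging over birth moments gives the exposure E, r times time squared, divided by 3, the turnover-time integral met by the average target. For larch, E is 81.8 mM·min.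
- Third link: at the last readings of red and blue, the mean side product is 0.140 mM, with an exposure of 11.5 mM·min. That gives κ as a reading of 0.00529 mM⁻¹ min⁻¹, soft with a scatter of 1 percentage point per reading.
- Fourth link: at fixed time, E rises with catalyst, so I rank larch first, and the first estimate for larch is a share of 56.7%.
- The weak link is that linearity, since target lost no longer carries hazard. Solving for c(target), with gain r and loss κ times c(target) squared, gives a share of tanh(u)/u, where u is time times the root of κr. For larch, u is 1.14, so I commit to 71.5%.
- Birch holds the highest catalyst charge, so by the same exposure I put birch last. As a rough estimate for birch, I stop the constant rate where it adds up to the substrate charge, at 32.6 min, which gives a share of 51.3%.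
- The forecast, with “More catalyst gives better selectivity.”, gives birch > elm > oak > alder > larch, 98.7% and 74%, the reverse of my order.
- The flasks give larch > alder > oak > elm > birch, with 94.5% for larch and 60.7% for birch.

    substrate + free catalyst → catalyst intermediate A (k = 3460 M⁻¹ s⁻¹, Ea = 12.0 kJ mol⁻¹)
    catalyst intermediate A → catalyst intermediate B (k = 1.75 s⁻¹, Ea = 59.0 kJ mol⁻¹)
    partner + catalyst intermediate B ⇌ catalyst intermediate C (K = 55.2 M⁻¹, k = 21.5 M⁻¹ s⁻¹, Ea = 46.0 kJ mol⁻¹, ΔH = −41.0 kJ mol⁻¹)
    catalyst intermediate C → by-product + catalyst intermediate D (k = 2.64 s⁻¹, Ea = 71.0 kJ mol⁻¹)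
    catalyst intermediate D ⇌ free catalyst + target (K = 0.0809 M, k = 2.55 s⁻¹, Ea = 70.0 kJ mol⁻¹, ΔH = −21.0 kJ mol⁻¹)
    target + by-product → side product (k = 0.0123 M⁻¹ s⁻¹, Ea = 49.0 kJ mol⁻¹)
    2 substrate → self-condensation product (k = 7.03 × 10⁻⁵ M⁻¹ s⁻¹, Ea = 75.0 kJ mol⁻¹)
    partner → decomposed reagent (k = 1.36 × 10⁻⁴ s⁻¹, Ea = 85.0 kJ mol⁻¹)
    (constants at 0 °C)

- The ranking stands, but larch keeps 94.5% where I reckoned 71.5%. With k6 from the scheme in place of κ, the exposure of larch gives a loss of 6.04%, against 5.50% simulated. The neighbouring flask is larch with 6.2 × 10⁻⁴ mM of free catalyst. Its turnover reckons to 3.80% of the substrate, and the table holds 3.28% target and 0.0481% side product. Its exposure is 20.3 mM·min, which gives a loss of 1.50%, and its simulated share is 98.6%.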